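# Proposed total synthesis of CNP0319155.2 by a C1–C2 macro-aldol closure

## Structural features

The target is a germacranolide: a ten-membered carbocycle (C1–C10) with an α-methylene-γ-butyrolactone (O–C6, C7, C11=C13, C12=O) cis-fused across C6–C7 and a cis-1,10-epoxide whose C10 carries the methyl group. The only ring alkene is the Z-trisubstituted C4=C5; it bears the free C15 hydroxymethyl group and lies between the C3 acetate and the lactone carbinol C6. C6, C7 and C8 are contiguous stereocentres (lactone oxygen, C11 branch, methacrylate oxygen) with the C11 branch anti to both neighbouring oxygens. The fully substituted C10 is adjacent to C1, and C3 is separated from C1 only by the C2 methylene (1R,3S,6S,7R,8R,10S). Fragile groups are the epoxide (acid, transannular attack by C4=C5), the α-methylene lactone and the methacrylate (nucleophiles, base), and the C3 acetate next to the free C15 alcohol (acyl shift); O6 and O8 are both placed to lactonise onto C12. The real difficulty is to close a strained ten-membered ring that contains a Z-trisubstituted alkene while six oxygen functions are kept in different states, and to set the stereotriad and the quaternary C10 without a rigid template. The key step exploits the 1,3-relationship of the oxygens on C1 and C3 through C2 together with the position of C1 next to the quaternary, oxygenated C10. A C3 methyl ketone and a C1 aldehyde are an aldol pair, the aldehyde cannot enolise, and its α-oxygen can direct the new C1 centre, which later becomes the epoxide carbon by displacement with inversion.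

## Logic of the disconnections

42 to 41: the O15–Si bond is cut last. The primary allylic alcohol beside the C3 acetate is then never present during an oxidation or an acylation. The forward step must remove a robust silyl ether without opening the epoxide or moving the acetate.

41 to 38 (and 38 to 37): the O6–C12 lactone bond is cut and C12 returned to the alcohol level. The Michael acceptor is thereby absent from every enolate, hydride and alkoxide step. The demand is an oxidation that takes the primary allylic C12 alcohol ahead of the secondary allylic C6 alcohol, with O8 already acylated so that only O6 can close.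

37 to 36, 35 and 34: the C1–O bond of the epoxide is cut to a C10 alcohol and a C1 sulfonate, and the C8 ester is cut to the alcohol. The epoxide configuration then follows from two carbinol centres and an inversion at C1, not from a face-selective epoxidation. The forward sequence must free O8 and O10 together, acylate O8 only, and close the oxirane faster than any ester exchange.

34 to 33, 32 and 31: the C1 sulfonate, the C3 acetate and the C3–H bond all trace back to one β-hydroxy ketone. The demand is a hydroxyl-directed anti reduction inside a medium ring and a distinction between two secondary alcohols (allylic C3 against neopentyl-like C1).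

31 to 28 (key disconnection): the C1–C2 bond is cut, opening the ten-membered ring to a Z-methyl enone tethered to an α-alkoxy aldehyde. All other stereocentres can then be built on an open chain. The forward step has to close a ten-membered ring by an enolate addition and set C1 syn to the C10 oxygen. Three protecting-group changes serve this:
- O10 and O8 carry PMB groups: both chelate, and both are removed together under neutral oxidative conditions once the mesylate and acetate are in place.
- O12 carries TBS, which distinguishes it from the primary C1 silyl ether during the direct oxidation of step 16.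
- O6 keeps triethylsilyl and O15 keeps TBDPS.

28 to 25 and 26: the C3–C4 bond is cut to a Z-iodoalkene and an acetyl anion equivalent. The coupling must keep the alkene geometry and tolerate the aldehyde.

25 to 24, 23 and 21: the C1 aldehyde is traced to a primary silyl ether, and the C4–I and C5–H bonds to an alkyne next to the free C6 carbinol. The hydroxyl-directed trans-hydroalumination must deliver the Z geometry and not expel the C15 silyloxy group.

21 to 18 and 19: the C5–C6 bond is cut to an aldehyde and a propargyl silyl ether. The addition must set C6 anti to the C11 branch; the PMB ether on O8 is placed to enforce this by chelation.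

18 to 17, 16 and 15: the C6 aldehyde is traced to a primary alcohol, and the two PMB ethers to two cyclic p-methoxybenzylidene acetals of a 1,3-diol and a 1,2-diol. One reductive opening then puts PMB on the secondary O8 and the tertiary O10 and frees both primary alcohols. The demand is that the less hindered C6 alcohol is oxidised ahead of the C1 alcohol.

15 to 10 and 12 (12 from 11): the C7–C11 bond is cut to a trans-epoxy alcohol and a 2-metallated allyl silyl ether. SN2 opening at C7 fixes the 7,8-anti relationship. The forward step needs attack at C7, not C8.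

10 to 9 and 7: the two C–O bonds of the oxirane are cut to an E-allylic alcohol, and the alkene to the propargylic alcohol. Absolute configuration at C7 and C8 comes from the tartrate ligand.

7 to 6, then to 4 and 2, then to 3 and 1: the acetal is traced to a PMB ether beside the free tertiary alcohol, and the C8–C9 bond is cut to an acetylide and a 2,2-disubstituted epoxide. C10 is bought as a stereocentre in 1.

## Other disconnections considered

Alternative 1: the cut is C5–C6, with C3–C8 re-formed, which contracts the ten-membered ring to a cyclohexene carrying two alkenyl groups. In the forward sense a potassium alkoxide undergoes an anionic oxy-Cope shift and the enolate is silylated to give the bis(enol ether) A1.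
- In its favour: the ring is made by expansion, so no high dilution is needed and the charge-accelerated shift pays for the ring strain. This reaction class has long precedent for ten-membered rings. On the ring-forming event itself this route is the better of the two.
- Against it here: A1 holds only the C6 stereocentre. C3 and C8 are at the ketone level, C4 lacks C15, and the C7 side chain is a two-carbon unit without C13. The C15 hydroxymethyl group, the carbinol centres at C3 and C8, the C7 centre, the epoxide and the methylene group would all have to be introduced on a flexible, transannularly reactive cyclodecadiene.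
- Comparison: the chosen plan leaves only C1 and C3 to be set on the ring and needs far fewer operations after ring closure. Both routes use a strong potassium base at low temperature, so they are equal in functional-group demands at the key step.

Alternative 2: the cut is C7–C8. In the forward sense CrCl2 (divalent chromium) turns a 3-(bromomethyl)butenolide into an allylchromium that adds through C7 to a tethered C8 aldehyde, giving A2 with the exocyclic methylene in place.
- In its favour: A2 already contains the lactone, the C3 acetate, both ring alkenes and the C8 alcohol, so only methacryloylation, epoxidation and desilylation would remain. In step economy after ring closure it is clearly the better route. The tether forces the new bond onto the butenolide face that carries C5, so the cis ring fusion follows from connectivity. Chromium-mediated allylations are an established way to close medium rings, so on precedent it is also the better.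
- Against it here: the open-chain substrate must already carry the Z-trisubstituted C1=C10 alkene, the C3 centre and a base-sensitive bromomethyl butenolide with an acidic C6 hydrogen. C8 is decided in the macrocyclic transition state with no independent control. The epoxide would then depend on a face- and site-selective epoxidation of C1=C10 beside C4=C5, carried out with the α-methylene lactone present.
- Comparison: the chosen plan sets C7 and C8 on the open chain by SN2 opening of a Sharpless epoxide and sets the epoxide by stereospecific displacement. It is therefore the more predictable in stereochemistry, but longer and mechanistically less proven at its key step.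

Alternative 3: the cut re-forms the C6–C10 bond, folding the ten-membered ring into a hydroazulene. In the forward sense the C6 alkoxide of a mesylate fragments (Grob) to the C6 ketone and the Z-C1=C10 alkene, giving A3.
- In its favour: the ring is unveiled from a rigid bicycle with release of strain and without dilution. The Z geometry of C1=C10 is fixed stereospecifically by the anti-periplanar arrangement, and C3, C7 and C8 are set on a conformationally defined framework. On ring formation and on control of that alkene it is the equal or the better of the chosen plan.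
- Against it here: A3 still needs a face-selective reduction of the C6 ketone next to an enolisable C7, lactonisation, α-methylenation with a strong base, exchange of the C3 protecting group for acetate and a face-selective epoxidation. The bicyclic substrate with two fully substituted carbons is itself long to prepare.
- Comparison: the chosen plan derives the C1 and C3 oxygens and the epoxide directly from the ring-closing event and needs no enolate chemistry after the lactone exists. The ring-closing step of Alternative 3 rests on firmer mechanistic ground.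

Key step: step 18

Remark on numbering: locants C1–C15 in names are the germacrane locants of the atoms in 42.
Remark on acetal carbons: the p-methoxybenzylidene acetal carbons are carried as epimer mixtures (unspecified in SMILES) and are destroyed in step 10.
Remark on starting materials: 1, 3, 11 and 26 are taken as commercial.
Remark on configuration: the C1 carbinol of 31 must be syn to the C10 oxygen, because closure with inversion then gives the cis-epoxide encoded in the target; the substrate 28 and product 31 of the key step are consistent with this and needed no stereochemical correction.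

## Route

Step 1
Reactants: 1 (R)-2-methylglycidol
Product: 2 (S)-2-[(4-methoxybenzyloxy)methyl]-2-methyloxirane
Conditions: NaH, 4-MeOC6H4CH2Cl, Bu4NI (cat.), THF, 0 °C to rt
Reagents that add atoms: 4-methoxybenzyl chloride COc1ccc(CCl)cc1
Why: Williamson etherification of the primary alkoxide; the Payne rearrangement of 1 is degenerate and stereoretentive, so C10 is untouched.

Step 2
Reactants: 3 prop-2-yn-1-ol
Product: 4 4-methoxybenzyl propargyl ether
Conditions: NaH, 4-MeOC6H4CH2Cl, Bu4NI (cat.), THF, 0 °C to rt
Reagents that add atoms: 4-methoxybenzyl chloride COc1ccc(CCl)cc1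
Why: Williamson etherification; the PMB ether allows metallation of the alkyne in step 3 and is removed oxidatively in step 4.

Step 3
Reactants: 4 4-methoxybenzyl propargyl ether; 2 (S)-2-[(4-methoxybenzyloxy)methyl]-2-methyloxirane
Product: 6 (S)-1,6-bis(4-methoxybenzyloxy)-2-methylhex-4-yn-2-ol, via lithium acetylide 5 (not isolated)
Conditions: n-BuLi, THF, −78 °C; BF3·OEt2; then 2, −78 °C
Reagents that add atoms: none
Why: Yamaguchi–Hirao alkynylation: the BF3-activated 2,2-disubstituted epoxide is opened by the acetylide at its unsubstituted carbon, forming C8–C9 and leaving the C10 configuration of 2 intact.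

Step 4
Reactants: 6 (S)-1,6-bis(4-methoxybenzyloxy)-2-methylhex-4-yn-2-ol
Product: 7 4-[(4S)-2-(4-methoxyphenyl)-4-methyl-1,3-dioxolan-4-yl]but-2-yn-1-ol
Conditions: DDQ (2.3 equiv), 4 Å molecular sieves, CH2Cl2, 0 °C; then aq. NaHCO3
Reagents that add atoms: none
Why: DDQ oxidation of PMB ethers: the oxocarbenium ion beside the free C10 hydroxyl is trapped as the five-membered p-methoxybenzylidene acetal (oxidative acetalisation), while the isolated propargylic PMB ether is cleaved to the alcohol on aqueous work-up.

Step 5
Reactants: 7 4-[(4S)-2-(4-methoxyphenyl)-4-methyl-1,3-dioxolan-4-yl]but-2-yn-1-ol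
Product: 9 (E)-4-[(4S)-2-(4-methoxyphenyl)-4-methyl-1,3-dioxolan-4-yl]but-2-en-1-ol, via cyclic alkenylaluminate 8 (not isolated)
Conditions: NaAlH2(OCH2CH2OMe)2, THF, 0 °C to rt; aq. Rochelle salt
Reagents that add atoms: none
Why: Alkoxide-directed trans-hydroalumination of a propargylic alcohol followed by protonolysis gives only the E-allylic alcohol; the acetal is inert to the aluminate.

Step 6
Reactants: 9 (E)-4-[(4S)-2-(4-methoxyphenyl)-4-methyl-1,3-dioxolan-4-yl]but-2-en-1-ol
Product: 10 [(2R,3R)-3-{[(4S)-2-(4-methoxyphenyl)-4-methyl-1,3-dioxolan-4-yl]methyl}oxiran-2-yl]methanol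
Conditions: Ti(OiPr)4 (cat.), D-(−)-diisopropyl tartrate (cat.), t-BuOOH, 4 Å molecular sieves, CH2Cl2, −20 °C
Reagents that add atoms: tert-butyl hydroperoxide CC(C)(C)OO
Why: Sharpless asymmetric epoxidation; the D-tartrate complex delivers oxygen to one face of the E-allylic alcohol and sets C7 and C8 under reagent control, independent of the remote C10 centre.

Step 7
Reactants: 11 2-bromoprop-2-en-1-ol
Product: 12 (2-bromoallyloxy)(tert-butyl)dimethylsilane
Conditions: t-BuMe2SiCl, imidazole, CH2Cl2, 0 °C to rt
Reagents that add atoms: tert-butyldimethylsilyl chloride CC(C)(C)[Si](C)(C)Cl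
Why: Standard silylation; the TBS group later distinguishes O12 from the primary C1 triethylsilyl ether in step 16.

Step 8
Reactants: 12 (2-bromoallyloxy)(tert-butyl)dimethylsilane; 10 [(2R,3R)-3-{[(4S)-2-(4-methoxyphenyl)-4-methyl-1,3-dioxolan-4-yl]methyl}oxiran-2-yl]methanol
Product: 15 (2S,3R)-2-[3-(tert-butyldimethylsilyloxy)prop-1-en-2-yl]-4-[(4S)-2-(4-methoxyphenyl)-4-methyl-1,3-dioxolan-4-yl]butane-1,3-diol, via alkenyllithium 13 (not isolated), via alkenylmagnesium bromide 14 (not isolated)
Conditions: 12 (4 equiv), t-BuLi, Et2O, −78 °C; MgBr2·OEt2; CuI (cat.); then 10, THF, −78 to −30 °C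
Reagents that add atoms: none
Why: Copper-catalysed alkenyl Grignard opening of a trans-2,3-epoxy alcohol at C2 (here C7) with inversion gives the 1,3-diol and fixes the 7,8-anti relationship; attack at C8 is further disfavoured by the neopentyl-like C9 branch, and the reagent is made by Br–Li exchange and kept cold to suppress β-elimination of silanolate.

Step 9
Reactants: 15 (2S,3R)-2-[3-(tert-butyldimethylsilyloxy)prop-1-en-2-yl]-4-[(4S)-2-(4-methoxyphenyl)-4-methyl-1,3-dioxolan-4-yl]butane-1,3-diol
Product: 16 bis(4-methoxybenzylidene) acetal (O6/O8 1,3-dioxane; O1/O10 1,3-dioxolane; O12-TBS)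
Conditions: 4-MeOC6H4CH(OMe)2, PPTS (cat.), CH2Cl2, rt
Reagents that add atoms: 4-methoxybenzaldehyde dimethyl acetal COc1ccc(C(OC)OC)cc1
Why: Acid-catalysed transacetalisation converts the 1,3-diol into the six-membered p-methoxybenzylidene acetal; the allylic TBS ether and the dioxolane survive PPTS in an aprotic solvent.

Step 10
Reactants: 16 bis(4-methoxybenzylidene) acetal
Product: 17 C1/C6-diol (O8-PMB; O10-PMB; O12-TBS)
Conditions: i-Bu2AlH (excess), CH2Cl2, −78 to 0 °C; aq. Rochelle salt
Reagents that add atoms: none
Why: Reductive opening of p-methoxybenzylidene acetals: aluminium binds the less hindered primary oxygen of each acetal, so the PMB groups end on the secondary O8 and the tertiary O10 and both primary alcohols are freed.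

Step 11
Reactants: 17 C1/C6-diol
Product: 18 C6 aldehyde (C1 hydroxyl free; O8-PMB; O10-PMB; O12-TBS)
Conditions: TEMPO (cat.), PhI(OAc)2 (1.05 equiv), CH2Cl2, 0 °C
Reagents that add atoms: none
Why: Oxoammonium (TEMPO) oxidation is sensitive to hindrance: the C6 carbinol on a tertiary carbon should react ahead of the neopentyl C1 carbinol on the alkoxy-bearing quaternary C10; no base is present, so the α-alkenyl aldehyde is neither epimerised nor conjugated.

Step 12
Reactants: 3 prop-2-yn-1-ol
Product: 19 tert-butyldiphenyl(prop-2-yn-1-yloxy)silane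
Conditions: t-BuPh2SiCl, imidazole, CH2Cl2, rt
Reagents that add atoms: tert-butyldiphenylsilyl chloride CC(C)(C)[Si](Cl)(c1ccccc1)c1ccccc1
Why: Standard silylation of a primary alcohol.

Step 13
Reactants: 19 tert-butyldiphenyl(prop-2-yn-1-yloxy)silane; 18 C6 aldehyde
Product: 21 C6 propargylic alcohol (C4–C15 alkyne arm; C1 hydroxyl free), via alkynylmagnesium bromide 20 (not isolated)
Conditions: 19 (3.5 equiv), EtMgBr, THF, 0 °C; then 18, CH2Cl2/Et2O, −78 to −20 °C
Reagents that add atoms: none
Why: Alkynyl Grignard addition under 1,3-chelation control (Cram–Reetz model): magnesium bridges the aldehyde and the O8 PMB ether in a six-membered chelate and the nucleophile enters anti to the C11 branch on C7, giving the 6,7-anti carbinol with O6 and O8 syn; excess reagent deprotonates the free C1 hydroxyl.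

Step 14
Reactants: 21 C6 propargylic alcohol
Product: 23 (Z)-C4-iodo C4=C5 alkene diol, via cyclic alkenylaluminate 22 (not isolated)
Conditions: NaAlH2(OCH2CH2OMe)2, THF, 0 °C to rt; then I2, THF, −78 °C
Reagents that add atoms: iodine II
Why: Hydroxyl-directed trans-hydroalumination puts hydride on C5 and aluminium on C4 in a five-membered aluminate; iodinolysis with retention gives the Z-iodoalkene (iodine cis to C6), which fixes the ring-alkene geometry; elimination of the C15 silyloxy group to an allene is avoided by mild temperature and cold iodination.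

Step 15
Reactants: 23 (Z)-C4-iodo C4=C5 alkene diol
Product: 24 O6/O1 bis(triethylsilyl) ether
Conditions: Et3SiOTf, 2,6-lutidine, CH2Cl2, −78 °C
Reagents that add atoms: triethylsilyl trifluoromethanesulfonate CC[Si](CC)(CC)OS(=O)(=O)C(F)(F)F
Why: Silylation of both hydroxyls; O6 must be capped before the ketone is unveiled because a free Z-γ-hydroxy enone would close to a furan.

Step 16
Reactants: 24 O6/O1 bis(triethylsilyl) ether
Product: 25 C1 aldehyde (O6-TES retained)
Conditions: (COCl)2, DMSO, CH2Cl2, −78 to −40 °C; then Et3N
Reagents that add atoms: none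
Why: Under Swern conditions a primary triethylsilyl ether is converted directly into the aldehyde while secondary triethylsilyl, TBS and TBDPS ethers are untouched; the aldehyde formed has no α-hydrogen.

Step 17
Reactants: 25 C1 aldehyde; 26 tributyl(1-ethoxyvinyl)stannane
Product: 28 seco keto aldehyde (Z-methyl enone; C1 aldehyde), via 2-ethoxydiene 27 (not isolated)
Conditions: Pd2(dba)3 (cat.), AsPh3, CuI (cat.), NMP, 40 °C; then 1 M aq. oxalic acid, THF, 0 °C
Reagents that add atoms: water O
Why: Stille coupling of the Z-iodoalkene with an acetyl anion equivalent proceeds with retention of geometry; brief mild-acid hydrolysis of the dienyl ether gives the methyl ketone with the acetyl group cis to C6.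

Step 18
Reactants: 28 seco keto aldehyde
Product: 31 ten-membered β-hydroxy enone (C1 carbinol), via potassium enolate 29 (not isolated), via potassium aldolate 30 (not isolated)
Conditions: KN(SiMe3)2 (1.05 equiv), THF (about 0.002 M), −78 °C, slow addition of 28; AcOH quench at −78 °C
Reagents that add atoms: none
Why: Proposed new method: KN(SiMe3)2 removes a proton from the C2 methyl group to give the kinetic cross-conjugated enolate 29; the C6 hydrogen is shielded by its silyl ether and the aldehyde has no α-hydrogen, so one nucleophile and one electrophile are present. C2 of 29 adds to the C1 carbonyl in a 10-exo-trig closure (enolate double bond inside the new ring) to give aldolate 30, which is protonated cold. The closest known reaction type is the KN(SiMe3)2-mediated macro-aldolisation of keto aldehydes, established for larger rings but not for a ten-membered carbocycle. The new C1 centre is controlled by chelation of potassium between the aldehyde oxygen and the C10 PMB ether oxygen, which holds C=O and C–O syn-periplanar so that C2 attacks across the face flanked by the small C10 methyl group, with the C9 branch turned away, giving C1–OH syn to the C10 oxygen. Closure against medium-ring strain is helped by the Z-enone, which turns the chain at C4=C5, and by the three branches on C6–C8, which restrict the rotamers of the tether. The step needs enolisation at the methyl group and not at C6, intramolecular ahead of intermolecular addition, and no retro-aldol or oxa-Michael reaction of 30; the bulky base at −78 °C, high dilution and the cold acidic quench are chosen to secure these.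

Step 19
Reactants: 31 ten-membered β-hydroxy enone
Product: 32 C1,C3-anti diol
Conditions: Me4NBH(OAc)3, MeCN/AcOH, −30 °C
Reagents that add atoms: none
Why: Saksena–Evans reduction: the C1 hydroxyl exchanges an acetate on boron and delivers hydride intramolecularly to the C3 carbonyl (1,2-reduction of the enone), giving the 1,3-anti (trans) diol with 3S; the silyl ethers survive acetic acid at this temperature.

Step 20
Reactants: 32 C1,C3-anti diol
Product: 33 C3 acetate
Conditions: Ac2O (1.1 equiv), 2,4,6-collidine, DMAP (cat.), CH2Cl2, −40 °C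
Reagents that add atoms: acetic anhydride CC(=O)OC(C)=O
Why: Kinetic acylation should discriminate the allylic C3 carbinol from the C1 carbinol, which is neopentyl-like beside the fully substituted C10; a hindered base, low temperature and one equivalent of anhydride are used.

Step 21
Reactants: 33 C3 acetate
Product: 34 C1 mesylate
Conditions: MsCl, Et3N, CH2Cl2, 0 °C
Reagents that add atoms: methanesulfonyl chloride CS(=O)(=O)Cl
Why: Sulfonylation through sulfene succeeds on hindered secondary alcohols; with C3 reduced, the C1 mesylate is no longer β to a carbonyl and does not eliminate.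

Step 22
Reactants: 34 C1 mesylate
Product: 35 C8,C10-diol
Conditions: DDQ (2.5 equiv), CH2Cl2/pH 7 buffer, 0 °C
Reagents that add atoms: none
Why: Oxidative cleavage of both PMB ethers under neutral buffered conditions leaves the mesylate, the allylic acetate and the three silyl ethers untouched; excess water suppresses acetal formation between O8 and O10.

Step 23
Reactants: 35 C8,C10-diol
Product: 36 C8 methacrylate
Conditions: methacrylic anhydride, Et3N, DMAP (cat.), CH2Cl2, 0 °C
Reagents that add atoms: methacrylic anhydride C=C(C)C(=O)OC(=O)C(C)=C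
Why: DMAP-catalysed acylation reaches only the secondary C8 hydroxyl, the tertiary C10 hydroxyl being unreactive; capping O8 before the base step prevents it from displacing the C1 mesylate to a tetrahydrofuran.

Step 24
Reactants: 36 C8 methacrylate
Product: 37 cis-1,10-epoxide
Conditions: NaH, THF, 0 °C to rt
Reagents that add atoms: none
Why: Intramolecular Williamson reaction (3-exo-tet): the C10 alkoxide displaces the C1 mesylate with inversion, turning the syn C1/C10 pair into the cis-epoxide (1R); the fully substituted C10 accelerates closure so that ester exchange should not compete.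

Step 25
Reactants: 37 cis-1,10-epoxide
Product: 38 C6,C12-diol
Conditions: HF·pyridine, excess pyridine, THF, 0 °C
Reagents that add atoms: none
Why: Buffered HF·pyridine removes the secondary triethylsilyl ether and the primary allylic TBS ether well before the primary TBDPS ether; the excess pyridine protects the epoxide.

Step 26
Reactants: 38 C6,C12-diol
Product: 41 O15-TBDPS ether of the target, via hydroxy enal 39 (not isolated), via lactol 40 (not isolated)
Conditions: TEMPO (cat.), PhI(OAc)2 (2.5 equiv), NaHCO3, CH2Cl2, rt
Reagents that add atoms: none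
Why: Oxidative lactonisation of a 1,4-diol: the oxoammonium oxidant takes the primary allylic C12 alcohol ahead of the secondary C6 alcohol, enal 39 closes to lactol 40 and this is oxidised to the lactone; O8 is already acylated, so only O6 can close, and the cis fusion follows from the C6/C7 configuration.

Step 27
Reactants: 41 O15-TBDPS ether of the target
Product: 42 target CNP0319155.2
Conditions: Bu4NF, AcOH (1:1), THF, 0 °C to rt
Reagents that add atoms: none
Why: Fluoride desilylation buffered with acetic acid keeps the medium near neutral, so the epoxide should not open and the C3 acetate should not shift to O15.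

## Compound list

1 | (R)-2-methylglycidol | C[C@@]1(CO)CO1 | starting material
2 | (S)-2-[(4-methoxybenzyloxy)methyl]-2-methyloxirane | C[C@@]1(COCc2ccc(OC)cc2)CO1 | intermediate
3 | prop-2-yn-1-ol (propargyl alcohol) | C#CCO | starting material
4 | 4-methoxybenzyl propargyl ether | C#CCOCc1ccc(OC)cc1 | intermediate
5 | lithium acetylide of 4 | [Li]C#CCOCc1ccc(OC)cc1 | intermediate
6 | (S)-1,6-bis(4-methoxybenzyloxy)-2-methylhex-4-yn-2-ol | COc1ccc(COCC#CC[C@](C)(O)COCc2ccc(OC)cc2)cc1 | intermediate
7 | 4-[(4S)-2-(4-methoxyphenyl)-4-methyl-1,3-dioxolan-4-yl]but-2-yn-1-ol (acetal carbon unspecified) | OCC#CC[C@]1(C)OC(c2ccc(OC)cc2)OC1 | intermediate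
8 | cyclic sodium alkenylaluminate from 7 (Al on C8, O6 bound to Al) | [Na+].COCCO[Al-]1(OCCOC)OCC=C1C[C@]2(C)OC(c3ccc(OC)cc3)OC2 | intermediate
9 | (E)-4-[(4S)-2-(4-methoxyphenyl)-4-methyl-1,3-dioxolan-4-yl]but-2-en-1-ol | OC/C=C/C[C@]1(C)OC(c2ccc(OC)cc2)OC1 | intermediate
10 | [(2R,3R)-3-{[(4S)-2-(4-methoxyphenyl)-4-methyl-1,3-dioxolan-4-yl]methyl}oxiran-2-yl]methanol | OC[C@H]1O[C@@H]1C[C@]2(C)OC(c3ccc(OC)cc3)OC2 | intermediate
11 | 2-bromoprop-2-en-1-ol | C=C(Br)CO | starting material
12 | (2-bromoallyloxy)(tert-butyl)dimethylsilane | C=C(Br)CO[Si](C)(C)C(C)(C)C | intermediate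
13 | [3-(tert-butyldimethylsilyloxy)prop-1-en-2-yl]lithium | [Li]C(=C)CO[Si](C)(C)C(C)(C)C | intermediate
14 | [3-(tert-butyldimethylsilyloxy)prop-1-en-2-yl]magnesium bromide | Br[Mg]C(=C)CO[Si](C)(C)C(C)(C)C | intermediate
15 | (2S,3R)-2-[3-(tert-butyldimethylsilyloxy)prop-1-en-2-yl]-4-[(4S)-2-(4-methoxyphenyl)-4-methyl-1,3-dioxolan-4-yl]butane-1,3-diol (C6 and C8 hydroxyls free; C11 branch anti to O8) | OC[C@H](C(=C)CO[Si](C)(C)C(C)(C)C)[C@H](O)C[C@]1(C)OC(c2ccc(OC)cc2)OC1 | intermediate
16 | bis(4-methoxybenzylidene) acetal of 15: 2-aryl-1,3-dioxane over O6/O8 carrying the C11 branch on C7, and 2-aryl-1,3-dioxolane over O1/O10 (acetal carbons unspecified) | C1[C@H](C(=C)CO[Si](C)(C)C(C)(C)C)[C@@H](C[C@]2(C)OC(c3ccc(OC)cc3)OC2)OC(c2ccc(OC)cc2)O1 | intermediate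
17 | HOCH2(C6)–C7H[C(=CH2)CH2OTBS]–C8H(OPMB)–C9H2–C10(CH3)(OPMB)–C1H2OH, configuration as in 15 | OC[C@H](C(=C)CO[Si](C)(C)C(C)(C)C)[C@H](OCc1ccc(OC)cc1)C[C@](C)(OCc1ccc(OC)cc1)CO | intermediate
18 | C6 aldehyde of 17 (C1 hydroxyl free) | O=C[C@H](C(=C)CO[Si](C)(C)C(C)(C)C)[C@H](OCc1ccc(OC)cc1)C[C@](C)(OCc1ccc(OC)cc1)CO | intermediate
19 | tert-butyldiphenyl(prop-2-yn-1-yloxy)silane | C#CCO[Si](c1ccccc1)(c1ccccc1)C(C)(C)C | intermediate
20 | alkynylmagnesium bromide of 19 | Br[Mg]C#CCO[Si](c1ccccc1)(c1ccccc1)C(C)(C)C | intermediate
21 | TBDPSOCH2(C15)–C4≡C5–C6H(OH)–C7H[C(=CH2)CH2OTBS]–C8H(OPMB)–C9H2–C10(CH3)(OPMB)–C1H2OH; O6 anti to the C11 branch, O6/O8 syn | CC(C)(C)[Si](c1ccccc1)(c1ccccc1)OCC#C[C@H](O)[C@H](C(=C)CO[Si](C)(C)C(C)(C)C)[C@H](OCc1ccc(OC)cc1)C[C@](C)(OCc1ccc(OC)cc1)CO | intermediate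
22 | cyclic disodium alkenylaluminate from 21 (Al on C4, O6 bound to Al, C1 alkoxide) | [Na+].[Na+].COCCO[Al-]1(OCCOC)O[C@H]([C@H](C(=C)CO[Si](C)(C)C(C)(C)C)[C@H](OCc2ccc(OC)cc2)C[C@](C)(OCc2ccc(OC)cc2)C[O-])C=C1CO[Si](c1ccccc1)(c1ccccc1)C(C)(C)C | intermediate
23 | (Z)-iodoalkene diol: I–C4(CH2OTBDPS)=C5H–C6H(OH)–…–C1H2OH, iodine cis to C6 | I/C(CO[Si](c1ccccc1)(c1ccccc1)C(C)(C)C)=C\[C@H](O)[C@H](C(=C)CO[Si](C)(C)C(C)(C)C)[C@H](OCc1ccc(OC)cc1)C[C@](C)(OCc1ccc(OC)cc1)CO | intermediate
24 | O6,O1-bis(triethylsilyl) ether of 23 | I/C(CO[Si](c1ccccc1)(c1ccccc1)C(C)(C)C)=C\[C@H](O[Si](CC)(CC)CC)[C@H](C(=C)CO[Si](C)(C)C(C)(C)C)[C@H](OCc1ccc(OC)cc1)C[C@](C)(OCc1ccc(OC)cc1)CO[Si](CC)(CC)CC | intermediate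
25 | C1 aldehyde: (Z)-iodoalkene with O6-TES and C10(CH3)(OPMB)–CHO | I/C(CO[Si](c1ccccc1)(c1ccccc1)C(C)(C)C)=C\[C@H](O[Si](CC)(CC)CC)[C@H](C(=C)CO[Si](C)(C)C(C)(C)C)[C@H](OCc1ccc(OC)cc1)C[C@](C)(OCc1ccc(OC)cc1)C=O | intermediate
26 | tributyl(1-ethoxyvinyl)stannane | CCCC[Sn](CCCC)(CCCC)C(=C)OCC | starting material
27 | 2-ethoxydiene: CH2=C(OEt)–C4(CH2OTBDPS)=C5H– (Z) on the chain of 25 | C=C(OCC)/C(CO[Si](c1ccccc1)(c1ccccc1)C(C)(C)C)=C\[C@H](O[Si](CC)(CC)CC)[C@H](C(=C)CO[Si](C)(C)C(C)(C)C)[C@H](OCc1ccc(OC)cc1)C[C@](C)(OCc1ccc(OC)cc1)C=O | intermediate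
28 | (6S,7R,8R,10S) seco keto aldehyde: CH3–C3(=O)–C4(CH2OTBDPS)=C5H (Z)–C6H(OTES)–C7H[C(=CH2)CH2OTBS]–C8H(OPMB)–C9H2–C10(CH3)(OPMB)–C1HO | CC(=O)/C(CO[Si](c1ccccc1)(c1ccccc1)C(C)(C)C)=C\[C@H](O[Si](CC)(CC)CC)[C@H](C(=C)CO[Si](C)(C)C(C)(C)C)[C@H](OCc1ccc(OC)cc1)C[C@](C)(OCc1ccc(OC)cc1)C=O | intermediate
29 | potassium C2–C3 enolate of 28 | [K+].C=C([O-])/C(CO[Si](c1ccccc1)(c1ccccc1)C(C)(C)C)=C\[C@H](O[Si](CC)(CC)CC)[C@H](C(=C)CO[Si](C)(C)C(C)(C)C)[C@H](OCc1ccc(OC)cc1)C[C@](C)(OCc1ccc(OC)cc1)C=O | intermediate
30 | potassium C1 aldolate of 31 | [K+].COc1ccc(CO[C@@H]2C[C@](C)(OCc3ccc(OC)cc3)[C@@H]([O-])CC(=O)/C(CO[Si](c3ccccc3)(c3ccccc3)C(C)(C)C)=C\[C@H](O[Si](CC)(CC)CC)[C@@H]2C(=C)CO[Si](C)(C)C(C)(C)C)cc1 | intermediate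
31 | ten-membered β-hydroxy enone: C1 carbinol syn to O10, C3 ketone, Z-C4=C5; O6-TES, O8-PMB, O10-PMB, O12-TBS, O15-TBDPS | COc1ccc(CO[C@@H]2C[C@](C)(OCc3ccc(OC)cc3)[C@@H](O)CC(=O)/C(CO[Si](c3ccccc3)(c3ccccc3)C(C)(C)C)=C\[C@H](O[Si](CC)(CC)CC)[C@@H]2C(=C)CO[Si](C)(C)C(C)(C)C)cc1 | intermediate
32 | C1,C3-anti diol of 31 (3S) | COc1ccc(CO[C@@H]2C[C@](C)(OCc3ccc(OC)cc3)[C@@H](O)C[C@H](O)/C(CO[Si](c3ccccc3)(c3ccccc3)C(C)(C)C)=C\[C@H](O[Si](CC)(CC)CC)[C@@H]2C(=C)CO[Si](C)(C)C(C)(C)C)cc1 | intermediate
33 | C3 acetate of 32 (C1 hydroxyl free) | COc1ccc(CO[C@@H]2C[C@](C)(OCc3ccc(OC)cc3)[C@@H](O)C[C@H](OC(C)=O)/C(CO[Si](c3ccccc3)(c3ccccc3)C(C)(C)C)=C\[C@H](O[Si](CC)(CC)CC)[C@@H]2C(=C)CO[Si](C)(C)C(C)(C)C)cc1 | intermediate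
34 | C1 mesylate of 33 | COc1ccc(CO[C@@H]2C[C@](C)(OCc3ccc(OC)cc3)[C@@H](OS(C)(=O)=O)C[C@H](OC(C)=O)/C(CO[Si](c3ccccc3)(c3ccccc3)C(C)(C)C)=C\[C@H](O[Si](CC)(CC)CC)[C@@H]2C(=C)CO[Si](C)(C)C(C)(C)C)cc1 | intermediate
35 | C8,C10-diol: C1 mesylate, C3 acetate, O6-TES, O12-TBS, O15-TBDPS | O[C@@H]1C[C@](C)(O)[C@@H](OS(C)(=O)=O)C[C@H](OC(C)=O)/C(CO[Si](c2ccccc2)(c2ccccc2)C(C)(C)C)=C\[C@H](O[Si](CC)(CC)CC)[C@@H]1C(=C)CO[Si](C)(C)C(C)(C)C | intermediate
36 | C8 methacrylate of 35 (C10 hydroxyl free) | C=C(C)C(=O)O[C@@H]1C[C@](C)(O)[C@@H](OS(C)(=O)=O)C[C@H](OC(C)=O)/C(CO[Si](c2ccccc2)(c2ccccc2)C(C)(C)C)=C\[C@H](O[Si](CC)(CC)CC)[C@@H]1C(=C)CO[Si](C)(C)C(C)(C)C | intermediate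
37 | cis-1,10-epoxide (1R,10S) with C3 acetate, C8 methacrylate, O6-TES, O12-TBS, O15-TBDPS | C=C(C)C(=O)O[C@@H]1C[C@]2(C)O[C@@H]2C[C@H](OC(C)=O)/C(CO[Si](c2ccccc2)(c2ccccc2)C(C)(C)C)=C\[C@H](O[Si](CC)(CC)CC)[C@@H]1C(=C)CO[Si](C)(C)C(C)(C)C | intermediate
38 | C6,C12-diol of 37 (O15-TBDPS retained) | C=C(C)C(=O)O[C@@H]1C[C@]2(C)O[C@@H]2C[C@H](OC(C)=O)/C(CO[Si](c2ccccc2)(c2ccccc2)C(C)(C)C)=C\[C@H](O)[C@@H]1C(=C)CO | intermediate
39 | C12 enal with free C6 hydroxyl | C=C(C)C(=O)O[C@@H]1C[C@]2(C)O[C@@H]2C[C@H](OC(C)=O)/C(CO[Si](c2ccccc2)(c2ccccc2)C(C)(C)C)=C\[C@H](O)[C@@H]1C(=C)C=O | intermediate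
40 | 6,12-lactol (C12 configuration unspecified) | C=C(C)C(=O)O[C@@H]1C[C@]2(C)O[C@@H]2C[C@H](OC(C)=O)/C(CO[Si](c2ccccc2)(c2ccccc2)C(C)(C)C)=C\[C@@H]2OC(O)C(=C)[C@@H]21 | intermediate
41 | O15-tert-butyldiphenylsilyl ether of the target | C=C(C)C(=O)O[C@@H]1C[C@]2(C)O[C@@H]2C[C@H](OC(C)=O)/C(CO[Si](c2ccccc2)(c2ccccc2)C(C)(C)C)=C\[C@@H]2OC(=O)C(=C)[C@@H]21 | intermediate
42 | CNP0319155.2 (1R,3S,6S,7R,8R,10S) | C=C(C)C(=O)O[C@@H]1C[C@]2(C)O[C@@H]2C[C@H](OC(C)=O)/C(CO)=C\[C@@H]2OC(=O)C(=C)[C@@H]21 | target

## Step count and least certain steps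

Total: 27 steps. Longest linear sequence: 24 steps (from 1 through steps 1, 3–6, 8–11 and 13–27).

Step 18 (key step, proposed new method). The ring may fail to close because intermolecular aldol addition and retro-aldol reversal are favoured by the strain of the ten-membered ring. The aldolate may add to C5 of the enone (oxa-Michael), and facial selectivity at C1 may be poor if potassium chelates weakly. Fallback with known chemistry: set out from 27, isolated by omitting the acid treatment of step 17. N-Bromosuccinimide in wet THF should convert the dienyl ether into the bromomethyl ketone F1. SmI2 in THF at −78 °C under high dilution should then give a samarium enolate (trivalent samarium) that closes onto the aldehyde in a Reformatsky-type aldol reaction, a process known for medium and large rings. This enolate chelates strongly and its aldolate is not basic. Protonation returns the route at 31.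

Step 8. The alkenylmetal may be lost by β-elimination of silanolate before it reacts, and some attack at C8 may compete. Fallback: set out from 10 with isopropenylmagnesium bromide and CuI (cat.), the simplest reagent of this reaction type, to give the isopropenyl diol F2. Acetalisation as in step 9 gives the bis-acetal F3, allylic hydroxylation of the isopropenyl methyl group with SeO2 (cat.) and t-BuOOH gives the allylic alcohol F4, and silylation with t-BuMe2SiCl returns the route at 16.

Step 11. Discrimination between the two primary alcohols may be poor, leading to over-oxidation at C1. Fallback: set out from 17. One equivalent of Et3SiCl at −78 °C should silylate the less hindered C6 hydroxyl to give the mono-silyl ether F5. Pivaloylation of the C1 hydroxyl gives the pivalate F6, and Swern oxidation converts the primary triethylsilyl ether directly into the aldehyde F7. Addition of 20 as in step 13 gives the propargylic alcohol F8, and the conditions of step 14 reduce the pivalate off as they form the iodoalkene, returning the route at 23.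

Step 13. Facial selectivity may be poor if the open Felkin pathway competes with chelation, and the α-alkenyl aldehyde may enolise. Fallback: set out from 21 obtained as a C6 epimer mixture. MnO2 oxidises only the propargylic alcohol to the ynone F9, and Noyori transfer hydrogenation with RuCl(p-cymene)[(R,R)-TsDPEN] in propan-2-ol sets C6 under reagent control, returning the route at 21.

Step 20. Site selectivity between the C3 and C1 hydroxyls may be poor, with diacetate formation. Fallback replacing steps 19 and 20: set out from 31. An Evans–Tishchenko reduction with acetaldehyde and SmI2 (cat.) gives the anti diol with the acetate on O1 by intramolecular hydride transfer, the C1 monoacetate F10. A base-mediated 1,3-acyl shift (DBU, toluene, with recycling) then moves the acetate to the less hindered allylic O3, returning the route at 33.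

## Further compounds

F1 | step 18 | bromomethyl ketone analogue of 28 (BrCH2–C3(=O)–, C1 aldehyde) | BrCC(=O)/C(CO[Si](c1ccccc1)(c1ccccc1)C(C)(C)C)=C\[C@H](O[Si](CC)(CC)CC)[C@H](C(=C)CO[Si](C)(C)C(C)(C)C)[C@H](OCc1ccc(OC)cc1)C[C@](C)(OCc1ccc(OC)cc1)C=O
F2 | step 8 | isopropenyl analogue of 15 (C6 and C8 hydroxyls free) | OC[C@H](C(C)=C)[C@H](O)C[C@]1(C)OC(c2ccc(OC)cc2)OC1
F3 | step 8 | bis(4-methoxybenzylidene) acetal of F2 | C1[C@H](C(C)=C)[C@@H](C[C@]2(C)OC(c3ccc(OC)cc3)OC2)OC(c2ccc(OC)cc2)O1
F4 | step 8 | C12 allylic alcohol from F3 (desilyl 16) | C1[C@H](C(=C)CO)[C@@H](C[C@]2(C)OC(c3ccc(OC)cc3)OC2)OC(c2ccc(OC)cc2)O1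
F5 | step 11 | O6-triethylsilyl ether of 17 (C1 hydroxyl free) | CC[Si](CC)(CC)OC[C@H](C(=C)CO[Si](C)(C)C(C)(C)C)[C@H](OCc1ccc(OC)cc1)C[C@](C)(OCc1ccc(OC)cc1)CO
F6 | step 11 | O1-pivalate of F5 | CC[Si](CC)(CC)OC[C@H](C(=C)CO[Si](C)(C)C(C)(C)C)[C@H](OCc1ccc(OC)cc1)C[C@](C)(OCc1ccc(OC)cc1)COC(=O)C(C)(C)C
F7 | step 11 | C6 aldehyde with O1-pivalate | O=C[C@H](C(=C)CO[Si](C)(C)C(C)(C)C)[C@H](OCc1ccc(OC)cc1)C[C@](C)(OCc1ccc(OC)cc1)COC(=O)C(C)(C)C
F8 | step 11 | O1-pivalate of 21 | CC(C)(C)[Si](c1ccccc1)(c1ccccc1)OCC#C[C@H](O)[C@H](C(=C)CO[Si](C)(C)C(C)(C)C)[C@H](OCc1ccc(OC)cc1)C[C@](C)(OCc1ccc(OC)cc1)COC(=O)C(C)(C)C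
F9 | step 13 | C6 ynone from 21 (C1 hydroxyl free) | CC(C)(C)[Si](c1ccccc1)(c1ccccc1)OCC#CC(=O)[C@H](C(=C)CO[Si](C)(C)C(C)(C)C)[C@H](OCc1ccc(OC)cc1)C[C@](C)(OCc1ccc(OC)cc1)CO
F10 | step 20 | C1 acetate with free C3 hydroxyl (regioisomer of 33) | COc1ccc(CO[C@@H]2C[C@](C)(OCc3ccc(OC)cc3)[C@@H](OC(C)=O)C[C@H](O)/C(CO[Si](c3ccccc3)(c3ccccc3)C(C)(C)C)=C\[C@H](O[Si](CC)(CC)CC)[C@@H]2C(=C)CO[Si](C)(C)C(C)(C)C)cc1
A1 | alternative 1 | ten-membered bis(enol ether) carrying the C6 stereocentre | COc1ccc(CO[C@H]2C/C=C(\O[Si](C)(C)C)C/C=C(C)\C/C(OC)=C2\CCO[Si](C)(C)C(C)(C)C)cc1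
A2 | alternative 2 | ten-membered C8 alcohol with cis-fused α-methylene lactone | O[C@@H]1C/C(C)=C\C[C@H](OC(C)=O)/C(CO[Si](C)(C)C(C)(C)C)=C\[C@@H]2OC(=O)C(=C)[C@@H]21
A3 | alternative 3 | Z,Z-cyclodecadienone with C3, C7 and C8 stereocentres | CC(C)(C)[Si](C)(C)O[C@@H]1C/C(C)=C\C[C@H](OCc2ccc(OC)cc2)/C(CO[Si](c2ccccc2)(c2ccccc2)C(C)(C)C)=C\C(=O)[C@@H]1CC(=O)OC(C)(C)C
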